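- A ratio of two amounts is what you follow in these flasks: the cJ you charge, set against the J demand of the X you charge, 0.100 M, which is two J for each X, since the bis adduct D holds two.

| flask | X | J | Q | remark | time |
|---|---|---|---|---|---|
| dusk | 0.050 M | 0.046 M | 0.015 M | run made earlier |  |
| noon | 0.050 M | 0.10 M | 0.015 M | run made earlier |  |
| alpha | 0.050 M | 0.0600 M | 0.0150 M |  | 5.0 d |
| beta | 0.050 M | 0.0750 M | 0.0150 M |  | 5.0 d |
| gamma | 0.050 M | 0.150 M | 0.0150 M |  | 5.0 d |

- dusk (time / d: D / %, X / %): 0.125: 0, 88; 0.417: 6, 75; 0.625: 10, 67; 1.04: 13, 61; 1.67: 19, 48; 2.08: 22, 41; 2.50: 24, 36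
- noon (time / d: D / %, X / %): 0.125: 1, 85; 0.417: 17, 55; 0.625: 32, 43; 1.04: 40, 31; 1.67: 57, 22; 2.08: 60, 19; 2.50: 63, 16

(standard deviation of a reading: 2 percentage points)



- D at the end, in percent of the X charged, for each flask in turn (alpha, beta, gamma)

- Each D takes two J, so cJ over the demand is a ceiling on D, counted as a fraction of the X charged. Once the ratio passes one, X is the limiting reagent and the ceiling stays at the X charged.
- My own reckoning gives ceilings of 46.0% for dusk and 100% for noon, then 60.0% for alpha and 75.0% for beta. Gamma has a ratio of 1.50, so its ceiling is 100%.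
- Now read how far the runs have climbed. At 2.50 d, dusk shows D at 52.2% of its ceiling and noon at 63.0%. These are readings, each with a scatter of 2 percentage points.
- The forecast gives 44%, 59% and 97%, each under its ceiling. For gamma it says “J is in excess, the mono adduct is almost fully converted”.

    X + J → Z + E (k = 0.640 M⁻¹ h⁻¹)
    J + Z → D + E (k = 1.50 M⁻¹ h⁻¹)
    2 X → G (k = 0.0290 M⁻¹ h⁻¹)
    Z + Q → Ul (k = 1.40 M⁻¹ h⁻¹)

- The flasks give 41.9%, 54.8% and 86.8%, so gamma ends 10 points lower than the forecast. At 5.00 d, gamma also holds Ul at 10.8% of the X charged. Use the demand again: had each X in gamma ended as D, 33.3% of its J would remain, but 38.5% does, which is more. Alpha stays under its ceiling of 60.0%: at 50.0 d it holds D at 45.3%, with J down to 0.00521% of its charge.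

The runs were computed with constants of no real substance; scatter was added.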